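## Retrosynthetic overview
1. Andrographolide comes from global desilylation of a tris-TBS α-alkylidene lactone, which is made by aldol/E1cB dehydration of a C12 aldehyde with (S)-3-TBSO-γ-butyrolactone. The chiral-pool lactone sets C14, and the dehydration sets the E-alkene.
2. The C12 aldehyde comes from DIBAL reduction of an ent-tetranor-labdane ethyl ester.
3. Key step: a Cp2TiCl radical bicyclization of a trans-epoxy-polyprene forms both rings, the 3α-OH, C4, C5, C9, C10 and the exocyclic C8=C17 alkene in one operation.
4. The epoxide is built by Sharpless AE of a terminal allylic alcohol. That alcohol comes from SeO2 oxidation of ethyl homofarnesoate, which is made from farnesol by Pd-catalysed carbonylation.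

Assumptions: (E,E)-farnesol, D-(−)-DET, Cp2TiCl2 and (S)-3-hydroxy-γ-butyrolactone are commercial. The C4 epimer from the bicyclization is separated chromatographically.

The target is an ent-labdane. It has 3α-OH (3R), axial 19-CH2OH syn to C20, 5β-H, 9β-H, 10α-CH3, (14S) and E-Δ12.

---

## Route

**Step 1**
Reactants: 1, (2E,6E)-farnesol
Product: 2, farnesyl ethyl carbonate
Conditions: ClCO2Et, pyridine, CH2Cl2, 0 °C
Reagents that add atoms: ethyl chloroformate, CCOC(=O)Cl
Why: Acylation of the primary allylic alcohol makes a Pd-ionizable leaving group and leaves the three olefins untouched.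

**Step 2**
Reactants: 2
Product: 3, ethyl (3E,7E)-4,8,12-trimethyltrideca-3,7,11-trienoate (ethyl homofarnesoate)
Conditions: Pd(PPh3)4 (5 mol%), CO (10 atm), EtOH, 60 °C
Reagents that add atoms: carbon monoxide, [C-]#[O+]; ethanol (solvent, supplies or exchanges the OEt), CCO
Why: Tsuji-type Pd-catalysed alkoxycarbonylation of an allylic carbonate (via π-allyl-Pd and CO insertion) occurs at the less hindered terminus and keeps the E geometry. This puts the ester carbon, which becomes C12, exactly one carbon beyond C11.

**Step 3**
Reactants: 3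
Product: 4, ethyl (3E,7E,11E)-13-hydroxy-4,8,12-trimethyltrideca-3,7,11-trienoate
Conditions: SeO2 (10 mol%), TBHP, salicylic acid, CH2Cl2, 25 °C; then NaBH4, EtOH, 0 °C
Reagents that add atoms: tert-butyl hydroperoxide, CC(C)(C)OO (oxygen source); selenium dioxide, O=[Se]=O
Why: Umbreit–Sharpless SeO2 allylic oxidation (ene/[2,3]) prefers the terminal olefin and its E-methyl (trans to the chain). NaBH4 reduces any over-oxidized aldehyde. This sets the future C19 carbon and the E-allylic alcohol needed for Step 4. Regioselectivity is modest, so the terminal-oxidation product is isolated by chromatography.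

**Step 4**
Reactants: 4
Product: 5, ethyl (3E,7E)-(11R,12R)-11,12-epoxy-13-hydroxy-4,8,12-trimethyltrideca-3,7-dienoate
Conditions: Ti(OiPr)4 (10 mol%), D-(−)-DET (12 mol%), TBHP, 4 Å MS, CH2Cl2, −20 °C
Reagents that add atoms: tert-butyl hydroperoxide, CC(C)(C)OO
Why: Sharpless asymmetric epoxidation is directed by the allylic OH, so the two non-allylic trisubstituted olefins are untouched. D-(−)-DET gives the (R,R) trans-epoxide, whose C3-equivalent carbon is R, which becomes C3 of the ent-series target.

**Step 5**
Reactants: 5
Product: 6, the TBS ether of 5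
Conditions: TBSCl, imidazole, DMF, 25 °C
Reagents that add atoms: tert-butyldimethylsilyl chloride, CC(C)(C)[Si](C)(C)Cl
Why: Silylation of the primary alcohol makes it inert to Ti(III) and keeps it as the future C19–O protecting group.

**Step 6**
Reactants: 6
Product: 7, ethyl ent-3α-hydroxy-19-(TBSO)-13,14,15,16-tetranorlabd-8(17)-en-12-oate
Conditions: Cp2TiCl (from Cp2TiCl2 2.2 equiv, Zn dust 5 equiv), THF, 25 °C, 4 h; aq. HCl workup
Reagents that add atoms: none
Why: Ti(III) radical epoxypolyene bicyclization. Homolysis of the epoxide C4–O bond gives a tertiary radical. It undergoes 6-endo/6-endo chair–chair cyclization onto C5=C10 and then C9=C8. The resulting C8 radical is trapped by Ti(III), and β-H elimination gives the exocyclic C8=C17 alkene. C3 keeps its configuration, and the chair–chair transition state sets the trans-decalin (C5, C9, C10) with 3-OH equatorial.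
Proposed new method: Cp2TiCl epoxypolyene cascades are precedented for gem-dimethyl termini (epoxyfarnesyl esters → 3-hydroxy-drim-8(12)-enes). A CH2OTBS-bearing, unsymmetrical C4 terminus is an extension of that chemistry. The C4 radical is planar, so axial CH2OTBS versus axial CH3 is decided only by the chair transition state and is expected to be poorly selective (about 1:1 to 2:1). The 4-epimer is removed by chromatography.

**Step 7**
Reactants: 7
Product: 8, the 3-O-TBS ether of 7
Conditions: TBSOTf, 2,6-lutidine, CH2Cl2, −78 → 0 °C
Reagents that add atoms: tert-butyldimethylsilyl triflate, CC(C)(C)[Si](C)(C)OS(=O)(=O)C(F)(F)F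
Why: The hindered equatorial 3-OH next to the quaternary C4 needs a silyl triflate. No stereocentre is touched, and the exocyclic alkene and ester survive.

**Step 8**
Reactants: 8
Product: 9, 3α,19-bis(TBSO)-ent-13,14,15,16-tetranorlabd-8(17)-en-12-al
Conditions: DIBAL-H (1.1 equiv), CH2Cl2, −78 °C; Rochelle salt workup
Reagents that add atoms: none
Why: Partial ester-to-aldehyde reduction at −78 °C (a stable tetrahedral aluminate). The aldehyde is not α-epimerizable at C9, since the only α-CH2 is C11.

**Step 9**
Reactants: 10, (S)-3-hydroxy-γ-butyrolactone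
Product: 11, (S)-4-(TBSO)oxolan-2-one
Conditions: TBSCl, imidazole, DMF, 25 °C
Reagents that add atoms: tert-butyldimethylsilyl chloride, CC(C)(C)[Si](C)(C)Cl
Why: Protection of the secondary OH. The (S) centre is untouched and becomes C14 (S) of the target.

**Step 10**
Reactants: 9 and 11
Product: 12, β-hydroxy lactone aldol adducts (C12/C13 diastereomer mixture; C14 fixed)
Conditions: LiHMDS, THF, −78 °C, 45 min; then 9, −78 °C, 2 h
Reagents that add atoms: none
Why: Lactone enolate aldol. The β-silyloxy enolate is stable at −78 °C, and both new stereocentres are destroyed in the next step, so their diastereoselectivity is irrelevant.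

**Step 11**
Reactants: 12
Product: 13, tris-TBS andrographolide, (E)-alkylidene lactone
Conditions: MsCl, Et3N, CH2Cl2, 0 °C; then DBU, 0 °C → 25 °C
Reagents that add atoms: none (the mesyl group is lost)
Why: Mesylation followed by E1cB elimination through the lactone enolate (the OMs leaves in preference to OTBS) gives the thermodynamically preferred E-trisubstituted alkene, with the decalinyl group trans to C=O. C14 is not involved.

**Step 12**
Reactants: 13
Product: 14, andrographolide
Conditions: HF·pyridine, THF/pyridine, 0 → 25 °C, 24–48 h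
Reagents that add atoms: none
Why: Buffered fluoride removes all three TBS ethers (C3, C19 and C14) without acid-promoted allylic rearrangement or lactone ring-opening.

---

## Compound list
1 | (2E,6E)-farnesol | CC(C)=CCC/C(C)=C/CC/C(C)=C/CO | starting material
2 | farnesyl ethyl carbonate | CCOC(=O)OC/C=C(\C)CC/C=C(\C)CCC=C(C)C | intermediate
3 | ethyl (3E,7E)-homofarnesoate | CCOC(=O)C/C=C(\C)CC/C=C(\C)CCC=C(C)C | intermediate
4 | ethyl (3E,7E,11E)-13-hydroxy-4,8,12-trimethyltrideca-3,7,11-trienoate | CCOC(=O)C/C=C(\C)CC/C=C(\C)CC/C=C(\C)CO | intermediate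
5 | (11R,12R)-epoxy alcohol | CCOC(=O)C/C=C(\C)CC/C=C(\C)CC[C@H]1O[C@]1(C)CO | intermediate
6 | TBS ether of 5 | CCOC(=O)C/C=C(\C)CC/C=C(\C)CC[C@H]1O[C@]1(C)CO[Si](C)(C)C(C)(C)C | intermediate
7 | ethyl ent-3α-hydroxy-19-TBSO-tetranorlabd-8(17)-en-12-oate | C=C1CC[C@@H]2[C@](C)(CO[Si](C)(C)C(C)(C)C)[C@H](O)CC[C@@]2(C)[C@@H]1CC(=O)OCC | intermediate
8 | 3,19-bis-TBS ester | C=C1CC[C@@H]2[C@](C)(CO[Si](C)(C)C(C)(C)C)[C@H](O[Si](C)(C)C(C)(C)C)CC[C@@]2(C)[C@@H]1CC(=O)OCC | intermediate
9 | C12 aldehyde | C=C1CC[C@@H]2[C@](C)(CO[Si](C)(C)C(C)(C)C)[C@H](O[Si](C)(C)C(C)(C)C)CC[C@@]2(C)[C@@H]1CC=O | intermediate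
10 | (S)-3-hydroxy-γ-butyrolactone | O=C1C[C@H](O)CO1 | starting material
11 | (S)-4-TBSO-oxolan-2-one | O=C1C[C@H](O[Si](C)(C)C(C)(C)C)CO1 | intermediate
12 | aldol adducts (C12, C13 unspecified) | C=C1CC[C@@H]2[C@](C)(CO[Si](C)(C)C(C)(C)C)[C@H](O[Si](C)(C)C(C)(C)C)CC[C@@]2(C)[C@@H]1CC(O)C3C(=O)OC[C@H]3O[Si](C)(C)C(C)(C)C | intermediate
13 | tris-TBS andrographolide | C=C1CC[C@@H]2[C@](C)(CO[Si](C)(C)C(C)(C)C)[C@H](O[Si](C)(C)C(C)(C)C)CC[C@@]2(C)[C@@H]1C/C=C3/C(=O)OC[C@H]3O[Si](C)(C)C(C)(C)C | intermediate
14 | andrographolide | C=C1CC[C@@H]2[C@](C)(CO)[C@H](O)CC[C@@]2(C)[C@@H]1C/C=C1/C(=O)OC[C@H]1O | target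

---

## Step count
Total steps: 12. Longest linear sequence: 11 (steps 1–8, then 10–12; step 9 is the lactone branch).

## Three steps most likely to fail
1. **Step 6 (Ti(III) bicyclization).** Risks are poor C4 diastereoselectivity, endocyclic alkene isomers, and Nugent–RajanBabu-type deoxygenation or β-OR elimination.
   Fallback: switch to an epoxide-initiated cationic bicyclization (MeAlCl2, −78 °C). Use the Z-configured epoxy-alcohol TBS ether, whose epoxide geometry fixes the axial CH2OTBS, and terminate the C8 cation with an allylsilane (CH2SiMe3) to give the exocyclic alkene.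
2. **Step 3 (SeO2 regioselectivity and yield).** Oxidation at the terminal olefin competes with the two internal trisubstituted olefins and gives about 30–40%.
3. **Step 10 (aldol/dehydration).** Risks are β-silyloxy elimination of the enolate, Z-alkene formation, and γ-epimerization at C14 under DBU.
   Fallback: change how C14 is set. Knoevenagel-condense aldehyde 9 with tetronic acid to give the 3-alkylidene-tetronic acid, then reduce the C14 ketone enantioselectively (CBS or Noyori transfer hydrogenation), with I2-catalysed Z→E isomerization if needed.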